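Late in the ash run, between 6.00 min and 8.00 min, the target gains 0.0125 min⁻¹ of the charge per minute, against 0.0250 min⁻¹ over the first 2.00 min, so the rate has fallen to half of its early value, with 83.8 % of the substrate still there.

| setting | ash | eta | zeta | epsilon |
|---|---|---|---|---|
| substrate | 0.050 M | 0.10 M | 0.10 M | 0.10 M |
| free catalyst | 0.5 mol% | 0.5 mol% | 0.5 mol% | 0.5 mol% |
| temperature | 70 °C | 70 °C | 40 °C | 10 °C |
| remark | run made earlier |  |  |  |
| time |  | 40 min | 40 min | 40 min |

ash run (percent of the substrate charged)

| time / min | target / % | substrate / % |
|---|---|---|
| 0.667 | 1.8 | 97.8 |
| 2.00 | 5.0 | 94.5 |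
| 4.00 | 9.8 | 89.0 |
| 6.00 | 13.2 | 87.1 |
| 8.00 | 15.7 | 83.8 |

(each reading ± 0.5 percentage points)

- the earlier runs do not show what temperature does; that part of a forecast is a guess
- no earlier run changes the charge of free catalyst; that part of a forecast is a guess

* the flask that comes out highest in amount of target, in percent of the substrate charged, or "all alike" when all lie within 1.5 percentage points (eta / zeta / epsilon / all alike)
* target at the end, in percent of the substrate charged, eta
* target at the end, in percent of the substrate charged, zeta
* target at the end, in percent of the substrate charged, epsilon

This reckoning takes the slowing to be free catalyst lost in pairs (second-order deactivation), an assumption that the ash run cannot prove. On it, c(free catalyst) falls as one over one plus t/τ, and the reciprocal of the rate climbs on a straight line. The catalyst lifetime τ, the time in which the pair loss halves c(free catalyst) from its start, is read by letting each mean rate stand for the rate at the middle of its stretch, which gives 5.00 min for the ash run. This reading is rough, since the late rate rests on a difference of two readings. The start rate is then 0.0300 min⁻¹, and the target follows S times the logarithm of one plus t/τ, where S, the start rate times τ, is 15.0 %. Put back into the curve, the two means cost little: it returns 5.05 % for the first stretch against the 5.0 % read, and 2.5 percentage points for the late stretch against the 2.5 points read. At 8.00 min the curve gives 14.3 % against the reading of 15.7 %, but that gap of 1.4 points is not the error of the means: τ and S rest on a few readings, each with a scatter of 0.5 points, and so carry that scatter.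

Eta looks nearly the same as the ash run, with the same mol%, but its substrate at 0.10 M is twice as concentrated, and so is its free catalyst. The start rate therefore doubles and τ falls to half, at 2.50 min, while S stays the same. At 40 min the ash flask reckons to 33.0 % and eta to 42.5 %, so eta ends higher. Temperature is a guess here, so this reckoning commits to eta alone and expects it highest.

The forecast, which differs from this reckoning on eta, gives 27 % for eta, 15 % for zeta and 2 % for epsilon, names eta as highest, and says that catalyst death “would give a plateau near 26%”.

The flasks give 41.9 % for eta, 15.3 % for zeta and 1.12 % for epsilon, with eta highest.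

    2 free catalyst → spent catalyst (k = 470 L mol⁻¹ min⁻¹, Ea = 37.0 kJ mol⁻¹)
    catalyst intermediate A → catalyst intermediate B (k = 287 min⁻¹, Ea = 72.0 kJ mol⁻¹)
    catalyst intermediate B → free catalyst + target (k = 54.0 min⁻¹, Ea = 86.0 kJ mol⁻¹)
    substrate + free catalyst ⇌ catalyst intermediate A (K = 8.31 L mol⁻¹, k = 167 L mol⁻¹ min⁻¹, Ea = 53.0 kJ mol⁻¹, ΔH = −10.0 kJ mol⁻¹)
    (constants at 70 °C)

The pairing of free catalyst into spent catalyst is the main reason eta stops where it does: without that step eta reaches 93.9 % instead of 41.9 %. The lifetime puts the lost share at t/(t+τ), or 94.1 % at 40 min, and the table holds 92.5 % of the catalyst as spent catalyst in eta. Carried unchanged to epsilon read at 25 min, eta's lifetime scales the 1.12 % of epsilon down to 0.948 %. That flask gives 0.674 %, close to the 0.700 % of plain proportion to time, with spent catalyst at 8.01 %.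

All runs are simulated for substances that don't exist.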